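**Retrosynthetic overview**
1. The tetronic acid is closed last, by Dieckmann condensation of the α-propanoyloxy ester 25, made from hydroxy ester 24.
2. Key disconnection: the CH2–CH2 bond between the CH2 next to the (S)-methyl carbon of the diene arm and the allylic CH2 of the Z-trisubstituted alkene. This gives alkylzinc iodide 23 and dihydropyran 5, joined by a nickel-catalysed ring-opening Negishi coupling.
3. Enabling feature: the tetronic acid ring oxygen O1 sits on C5, and the chain C5–CH2–C(CH3)=CH–CH2 ends at that allylic CH2. Tying this CH2 to the C5 oxygen gives a 3,6-dihydro-2H-pyran (O1, C2 carbinol carbon bearing CO2Et, C3H2, C4(CH3)=C5H, C6H2) whose endocyclic alkene can only be cis. Cleaving its allylic C6–O1 bond with a carbon nucleophile therefore gives the Z-alkene and the free C2 hydroxyl in one event.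
4. Fragments: 5 from glyoxylate-ene reaction, O-allylation and RCM; 23 from the Roche ester (vinyl iodide 14), pent-4-yn-1-ol (carboalumination/Pd coupling to the E,E-diene) and bromolactam 10 (Negishi coupling).
5. Ring order: dihydropyran (RCM, temporary) and pyrrolinone (condensation) first; the dihydropyran is opened in the key step; the tetronic acid (Dieckmann) is formed last.

Key step: step 14

Remark: the (S)-BINOL–titanium catalyst is assumed to give the (S)-configured ene product 3 (mirror image of the established (R)-ligand/(R)-product pairing); ethyl glyoxylate is cracked to the monomer before use.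

Step 1
Reactants: 1 ethyl glyoxylate; 2 isobutene (2-methylpropene)
Product: 3 ethyl (S)-2-hydroxy-4-methylpent-4-enoate
Conditions: (S)-BINOL/TiCl2(OiPr)2 (10 mol %), 4 Å MS, CH2Cl2, −30 °C
Reagents that add atoms: none
Why: Asymmetric glyoxylate-ene (carbonyl-ene) reaction; the BINOL–titanium Lewis acid chelates the glyoxylate and exposes one aldehyde face to the 1,1-disubstituted ene donor, which should set the (S)-carbinol centre.

Step 2
Reactants: 3 ethyl (S)-2-hydroxy-4-methylpent-4-enoate
Product: 4 ethyl (S)-2-(allyloxy)-4-methylpent-4-enoate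
Conditions: allyl bromide, Ag2O, Et2O, rt, dark
Reagents that add atoms: allyl bromide C=CCBr
Why: Silver(I) oxide-mediated Williamson-type O-allylation proceeds without a strong base, so the stereocentre α to the ester should not epimerise.

Step 3
Reactants: 4 ethyl (S)-2-(allyloxy)-4-methylpent-4-enoate
Product: 5 ethyl (S)-4-methyl-3,6-dihydro-2H-pyran-2-carboxylate
Conditions: Grubbs II (3 mol %), CH2Cl2 (0.02 M), 40 °C
Reagents that add atoms: none
Why: Ring-closing metathesis between the allyl ether and the 1,1-disubstituted alkene closes the six-membered ring with loss of ethylene, and the trisubstituted alkene formed is necessarily cis within the ring.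

Step 4
Reactants: 6 (S)-2-methylbutan-1-amine; 7 2,5-dimethoxy-2,5-dihydrofuran
Product: 8 1-[(S)-2-methylbutyl]-1,5-dihydro-2H-pyrrol-2-one
Conditions: aq. HCl (pH 1–2), H2O, rt; NaHCO3
Reagents that add atoms: none
Why: Acid hydrolysis of the bis-acetal unmasks (Z)-but-2-enedial, which condenses with the primary amine to a 2-hydroxypyrrole that tautomerises to the conjugated lactam (known condensation route to N-substituted 1,5-dihydropyrrol-2-ones); the side-chain stereocentre is not involved.

Step 5
Reactants: 8 1-[(S)-2-methylbutyl]-1,5-dihydro-2H-pyrrol-2-one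
Product: 10 3-bromo-1-[(S)-2-methylbutyl]-1,5-dihydro-2H-pyrrol-2-one, via trans-3,4-dibromolactam 9 (not isolated)
Conditions: Br2, CH2Cl2, 0 °C; then Et3N, 0 °C → rt
Reagents that add atoms: bromine BrBr
Why: Bromine addition to the C3=C4 bond followed by E1cB loss of HBr (acidic C3–H, β-bromide) is the standard α-bromination of α,β-unsaturated carbonyl compounds and should give the 3-bromo lactam.

Step 6
Reactants: 11 methyl (S)-3-hydroxy-2-methylpropanoate (Roche ester)
Product: 12 methyl (S)-3-[(tert-butyldimethylsilyl)oxy]-2-methylpropanoate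
Conditions: TBSCl, imidazole, CH2Cl2, 0 °C → rt
Reagents that add atoms: tert-butyldimethylsilyl chloride CC(C)(C)[Si](C)(C)Cl
Why: Imidazole-promoted silylation of the primary alcohol; the stereocentre is untouched.

Step 7
Reactants: 12 methyl (S)-3-[(tert-butyldimethylsilyl)oxy]-2-methylpropanoate
Product: 13 (S)-3-[(tert-butyldimethylsilyl)oxy]-2-methylpropanal
Conditions: DIBAL-H (1.05 equiv), CH2Cl2, −78 °C; Rochelle salt; used crude
Reagents that add atoms: none
Why: Partial ester reduction with DIBAL-H stops at the aluminium hemiacetal at −78 °C; cold, non-basic work-up and immediate use should preserve the α-stereocentre.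

Step 8
Reactants: 13 (S)-3-[(tert-butyldimethylsilyl)oxy]-2-methylpropanal
Product: 14 tert-butyl{[(2R,3E)-4-iodo-2-methylbut-3-en-1-yl]oxy}dimethylsilane
Conditions: CrCl2 (6 equiv), CHI3 (2 equiv), THF, 0 °C → rt
Reagents that add atoms: iodoform IC(I)I
Why: Takai olefination; the gem-dichromium carbenoid adds to the aldehyde and eliminates anti to give the (E)-vinyl iodide under near-neutral conditions that should not epimerise the α-centre.

Step 9
Reactants: 15 pent-4-yn-1-ol; 14 tert-butyl{[(2R,3E)-4-iodo-2-methylbut-3-en-1-yl]oxy}dimethylsilane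
Product: 17 (4E,6E,8R)-9-[(tert-butyldimethylsilyl)oxy]-4,8-dimethylnona-4,6-dien-1-ol, via alkenylalane 16 (not isolated)
Conditions: Me3Al (3 equiv), Cp2ZrCl2 (0.25 equiv), CH2Cl2, 0 °C → rt; then 14, ZnCl2 (cat.), Pd(PPh3)4 (5 mol %), THF, rt; aq. work-up
Reagents that add atoms: trimethylaluminium C[Al](C)C
Why: Zirconium-catalysed carboalumination adds methyl and aluminium syn across the terminal alkyne (Al at the terminus), and the Pd-catalysed alkenyl–alkenyl Negishi coupling retains both alkene geometries, so the (E,E)-diene should result.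

Step 10
Reactants: 17 (4E,6E,8R)-9-[(tert-butyldimethylsilyl)oxy]-4,8-dimethylnona-4,6-dien-1-ol
Product: 18 tert-butyl{[(2R,3E,5E)-9-iodo-2,6-dimethylnona-3,5-dien-1-yl]oxy}dimethylsilane
Conditions: I2, PPh3, imidazole, CH2Cl2, 0 °C
Reagents that add atoms: iodine II
Why: Appel iodination; SN2 displacement of the activated primary oxyphosphonium by iodide.

Step 11
Reactants: 18 tert-butyl{[(2R,3E,5E)-9-iodo-2,6-dimethylnona-3,5-dien-1-yl]oxy}dimethylsilane; 10 3-bromo-1-[(S)-2-methylbutyl]-1,5-dihydro-2H-pyrrol-2-one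
Product: 20 3-{(4E,6E,8R)-9-[(tert-butyldimethylsilyl)oxy]-4,8-dimethylnona-4,6-dien-1-yl}-1-[(S)-2-methylbutyl]-1,5-dihydro-2H-pyrrol-2-one, via alkylzinc iodide 19 (not isolated)
Conditions: Zn dust (TMSCl/BrCH2CH2Br-activated), LiCl, THF, 40 °C; then 10, Pd(OAc)2 (3 mol %), SPhos (6 mol %), THF, rt → 40 °C
Reagents that add atoms: none
Why: LiCl-mediated zinc insertion into the primary iodide and Pd-catalysed sp3–sp2 Negishi coupling with the activated α-bromo unsaturated lactam; the bulky biarylphosphine should make reductive elimination faster than β-hydride elimination.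

Step 12
Reactants: 20 3-{(4E,6E,8R)-9-[(tert-butyldimethylsilyl)oxy]-4,8-dimethylnona-4,6-dien-1-yl}-1-[(S)-2-methylbutyl]-1,5-dihydro-2H-pyrrol-2-one
Product: 21 3-[(4E,6E,8R)-9-hydroxy-4,8-dimethylnona-4,6-dien-1-yl]-1-[(S)-2-methylbutyl]-1,5-dihydro-2H-pyrrol-2-one
Conditions: HF·pyridine, pyridine, THF, 0 °C → rt
Reagents that add atoms: none
Why: Fluoride cleavage of the primary silyl ether under buffered, non-basic conditions that should leave the diene and the unsaturated lactam unchanged.

Step 13
Reactants: 21 3-[(4E,6E,8R)-9-hydroxy-4,8-dimethylnona-4,6-dien-1-yl]-1-[(S)-2-methylbutyl]-1,5-dihydro-2H-pyrrol-2-one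
Product: 22 3-[(4E,6E,8R)-9-iodo-4,8-dimethylnona-4,6-dien-1-yl]-1-[(S)-2-methylbutyl]-1,5-dihydro-2H-pyrrol-2-one
Conditions: I2, PPh3, imidazole, CH2Cl2, 0 °C
Reagents that add atoms: iodine II
Why: Appel iodination of the primary alcohol; the adjacent stereocentre is not involved.

Step 14
Reactants: 22 3-[(4E,6E,8R)-9-iodo-4,8-dimethylnona-4,6-dien-1-yl]-1-[(S)-2-methylbutyl]-1,5-dihydro-2H-pyrrol-2-one; 5 ethyl (S)-4-methyl-3,6-dihydro-2H-pyran-2-carboxylate
Product: 24 ethyl (2S,4Z,8S,9E,11E)-2-hydroxy-4,8,12-trimethyl-15-{1-[(S)-2-methylbutyl]-2-oxo-2,5-dihydro-1H-pyrrol-3-yl}pentadeca-4,9,11-trienoate, via alkylzinc iodide 23 (not isolated)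
Conditions: 22, Zn dust (activated), LiCl, THF, 40 °C; then 5, Ni(cod)2 (10 mol %), dppf (12 mol %), MgBr2·OEt2 (1 equiv), THF, 25 → 45 °C; aq. NH4Cl
Reagents that add atoms: none
Why: Proposed new method: Mg(II)/Zn(II) chelation between ring oxygen O1 and the ester carbonyl weakens the allylic C6–O1 bond, Ni(0)/dppf adds oxidatively with ring opening to an η3-allylnickel(II) alkoxide, the alkyl group of 23 is transferred from zinc, and C(sp3)–C(sp3) reductive elimination at the unsubstituted allyl terminus (former C6) forms the new CH2–CH2 bond. The closest known reaction types are the nickel-catalysed ring-opening cross-coupling of cyclic allylic ethers (2,5-dihydrofurans, 3,6-dihydro-2H-pyrans) with Grignard reagents and nickel-catalysed Negishi couplings of allylic electrophiles with alkylzinc halides; the new element is an alkylzinc nucleophile on an unstrained cyclic allylic ether. No ring is closed: the six-membered ring is opened, its endocyclic cis alkene becomes the acyclic Z-trisubstituted alkene, and the released alkoxide is the C2 hydroxyl needed for the tetronic acid. No new stereocentre is made; the (S)-carbinol carbon lies outside the allyl unit and the (R)-methyl centre β to zinc is not touched. The step needs bond formation at the CH2 terminus, secured by sterics against the fully substituted terminus, and retention of the Z geometry, secured because syn/anti exchange at the C(CH3)(CH2R) terminus would require a tertiary σ-allylnickel. It also needs suppression of β-hydride elimination, disfavoured in the coordinatively saturated (η3-allyl)(alkyl)Ni(dppf) species, and chemoselectivity, provided by the mild alkylzinc, which should leave the ethyl ester, the unsaturated lactam and the diene alone.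

Step 15
Reactants: 24 ethyl (2S,4Z,8S,9E,11E)-2-hydroxy-4,8,12-trimethyl-15-{1-[(S)-2-methylbutyl]-2-oxo-2,5-dihydro-1H-pyrrol-3-yl}pentadeca-4,9,11-trienoate
Product: 25 ethyl (2S,4Z,8S,9E,11E)-4,8,12-trimethyl-15-{1-[(S)-2-methylbutyl]-2-oxo-2,5-dihydro-1H-pyrrol-3-yl}-2-(propanoyloxy)pentadeca-4,9,11-trienoate
Conditions: (EtCO)2O, Et3N, DMAP (10 mol %), CH2Cl2, 0 °C → rt
Reagents that add atoms: propionic anhydride CCC(=O)OC(=O)CC
Why: DMAP-catalysed acylation of the secondary alcohol; the C–O bond at the stereocentre is not broken.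

Step 16
Reactants: 25 ethyl (2S,4Z,8S,9E,11E)-4,8,12-trimethyl-15-{1-[(S)-2-methylbutyl]-2-oxo-2,5-dihydro-1H-pyrrol-3-yl}-2-(propanoyloxy)pentadeca-4,9,11-trienoate
Product: 26 (S)-4-hydroxy-3-methyl-5-[(2Z,6S,7E,9E)-2,6,10-trimethyl-13-{1-[(S)-2-methylbutyl]-2-oxo-2,5-dihydro-1H-pyrrol-3-yl}trideca-2,7,9-trien-1-yl]furan-2(5H)-one (target)
Conditions: LiHMDS (3.5 equiv), THF, −78 → −20 °C, argon; 1 M HCl
Reagents that add atoms: none
Why: Dieckmann condensation: the propanoate enolate attacks the neighbouring ethyl ester (5-exo-trig), ethoxide leaves and deprotonation of the tetronic acid drives the closure; the oxygen-bearing stereocentre should survive at low temperature, and the excess base allows for reversible γ-deprotonation of the lactam, which should return to the conjugated lactam on acidic work-up.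

**Compound list**
1 | ethyl glyoxylate | CCOC(=O)C=O | starting material
2 | isobutene (2-methylpropene) | CC(C)=C | starting material
3 | ethyl (S)-2-hydroxy-4-methylpent-4-enoate | C=C(C)C[C@H](O)C(=O)OCC | intermediate
4 | ethyl (S)-2-(allyloxy)-4-methylpent-4-enoate | C=C(C)C[C@H](OCC=C)C(=O)OCC | intermediate
5 | ethyl (S)-4-methyl-3,6-dihydro-2H-pyran-2-carboxylate | CCOC(=O)[C@@H]1CC(C)=CCO1 | intermediate
6 | (S)-2-methylbutan-1-amine | CC[C@H](C)CN | starting material
7 | 2,5-dimethoxy-2,5-dihydrofuran (cis/trans mixture) | COC1C=CC(OC)O1 | starting material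
8 | 1-[(S)-2-methylbutyl]-1,5-dihydro-2H-pyrrol-2-one | CC[C@H](C)CN1CC=CC1=O | intermediate
9 | trans-3,4-dibromo-1-[(S)-2-methylbutyl]pyrrolidin-2-one (both trans diastereomers; ring centres not specified; not isolated) | CC[C@H](C)CN1CC(Br)C(Br)C1=O | intermediate
10 | 3-bromo-1-[(S)-2-methylbutyl]-1,5-dihydro-2H-pyrrol-2-one | CC[C@H](C)CN1CC=C(Br)C1=O | intermediate
11 | methyl (S)-3-hydroxy-2-methylpropanoate (Roche ester) | COC(=O)[C@@H](C)CO | starting material
12 | methyl (S)-3-[(tert-butyldimethylsilyl)oxy]-2-methylpropanoate | COC(=O)[C@@H](C)CO[Si](C)(C)C(C)(C)C | intermediate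
13 | (S)-3-[(tert-butyldimethylsilyl)oxy]-2-methylpropanal | O=C[C@@H](C)CO[Si](C)(C)C(C)(C)C | intermediate
14 | tert-butyl{[(2R,3E)-4-iodo-2-methylbut-3-en-1-yl]oxy}dimethylsilane | I/C=C/[C@@H](C)CO[Si](C)(C)C(C)(C)C | intermediate
15 | pent-4-yn-1-ol | C#CCCCO | starting material
16 | [(E)-5-(dimethylalumanyloxy)-2-methylpent-1-en-1-yl]dimethylalumane (alkenylalane; not isolated) | C[Al](C)/C=C(\C)CCCO[Al](C)C | intermediate
17 | (4E,6E,8R)-9-[(tert-butyldimethylsilyl)oxy]-4,8-dimethylnona-4,6-dien-1-ol | OCCC/C(C)=C/C=C/[C@@H](C)CO[Si](C)(C)C(C)(C)C | intermediate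
18 | tert-butyl{[(2R,3E,5E)-9-iodo-2,6-dimethylnona-3,5-dien-1-yl]oxy}dimethylsilane | ICCC/C(C)=C/C=C/[C@@H](C)CO[Si](C)(C)C(C)(C)C | intermediate
19 | [(4E,6E,8R)-9-[(tert-butyldimethylsilyl)oxy]-4,8-dimethylnona-4,6-dien-1-yl]zinc iodide (not isolated) | I[Zn]CCC/C(C)=C/C=C/[C@@H](C)CO[Si](C)(C)C(C)(C)C | intermediate
20 | 3-{(4E,6E,8R)-9-[(tert-butyldimethylsilyl)oxy]-4,8-dimethylnona-4,6-dien-1-yl}-1-[(S)-2-methylbutyl]-1,5-dihydro-2H-pyrrol-2-one | CC[C@H](C)CN1CC=C(CCC/C(C)=C/C=C/[C@@H](C)CO[Si](C)(C)C(C)(C)C)C1=O | intermediate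
21 | 3-[(4E,6E,8R)-9-hydroxy-4,8-dimethylnona-4,6-dien-1-yl]-1-[(S)-2-methylbutyl]-1,5-dihydro-2H-pyrrol-2-one | CC[C@H](C)CN1CC=C(CCC/C(C)=C/C=C/[C@@H](C)CO)C1=O | intermediate
22 | 3-[(4E,6E,8R)-9-iodo-4,8-dimethylnona-4,6-dien-1-yl]-1-[(S)-2-methylbutyl]-1,5-dihydro-2H-pyrrol-2-one | CC[C@H](C)CN1CC=C(CCC/C(C)=C/C=C/[C@@H](C)CI)C1=O | intermediate
23 | {(2R,3E,5E)-2,6-dimethyl-9-{1-[(S)-2-methylbutyl]-2-oxo-2,5-dihydro-1H-pyrrol-3-yl}nona-3,5-dien-1-yl}zinc iodide (not isolated) | CC[C@H](C)CN1CC=C(CCC/C(C)=C/C=C/[C@@H](C)C[Zn]I)C1=O | intermediate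
24 | ethyl (2S,4Z,8S,9E,11E)-2-hydroxy-4,8,12-trimethyl-15-{1-[(S)-2-methylbutyl]-2-oxo-2,5-dihydro-1H-pyrrol-3-yl}pentadeca-4,9,11-trienoate | CC[C@H](C)CN1CC=C(CCC/C(C)=C/C=C/[C@@H](C)CC/C=C(/C)C[C@H](O)C(=O)OCC)C1=O | intermediate
25 | ethyl (2S,4Z,8S,9E,11E)-4,8,12-trimethyl-15-{1-[(S)-2-methylbutyl]-2-oxo-2,5-dihydro-1H-pyrrol-3-yl}-2-(propanoyloxy)pentadeca-4,9,11-trienoate | CC[C@H](C)CN1CC=C(CCC/C(C)=C/C=C/[C@@H](C)CC/C=C(/C)C[C@H](OC(=O)CC)C(=O)OCC)C1=O | intermediate
26 | (S)-4-hydroxy-3-methyl-5-[(2Z,6S,7E,9E)-2,6,10-trimethyl-13-{1-[(S)-2-methylbutyl]-2-oxo-2,5-dihydro-1H-pyrrol-3-yl}trideca-2,7,9-trien-1-yl]furan-2(5H)-one | CC[C@H](C)CN1CC=C(CCC/C(C)=C/C=C/[C@@H](C)CC/C=C(/C)C[C@@H]2OC(=O)C(C)=C2O)C1=O | target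

**Summary**
Total step count: 16.
Longest linear sequence: 11 steps (11 → 26, steps 6–16).

**Steps most likely to fail**

Step 14 (proposed new method). Oxidative addition into the unstrained allylic C–O bond may be too slow, the diene may sequester the nickel catalyst, or β-hydride elimination and E/Z scrambling may intervene at the allylnickel stage. The fallback uses known chemistry and sets out from 5. Acylative ether cleavage with propanoyl chloride and catalytic ZnCl2 (CH2Cl2, 0 °C) proceeds by O-acylation of the ring oxygen and SN2 attack of chloride at the allylic CH2. It should give ethyl (S,Z)-6-chloro-4-methyl-2-(propanoyloxy)hex-4-enoate F1, which already carries the propanoate and keeps the Z alkene. A nickel-catalysed Negishi coupling of this primary allylic chloride with alkylzinc iodide 23 (made from 22 as in step 14; NiCl2·glyme, terpyridine or pybox ligand, DMA, 0 °C) forms the bond at the less hindered allyl terminus. The fallback comes back to the route at 25 and continues with step 16.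

Step 16. The amide base may deprotonate the γ-position of the unsaturated lactam in competition with the propanoate, leading to deconjugation, oxidation or intermolecular acylation, and prolonged exposure may erode the oxygen-bearing stereocentre. The fallback sets out from 25. The lactam is masked by soft enolisation (TBSOTf, Et3N, CH2Cl2, 0 °C) as ethyl (2S,4Z,8S,9E,11E)-15-{2-[(tert-butyldimethylsilyl)oxy]-1-[(S)-2-methylbutyl]-1H-pyrrol-3-yl}-4,8,12-trimethyl-2-(propanoyloxy)pentadeca-4,9,11-trienoate F2, which has no acidic ring C–H. Dieckmann closure (LiHMDS, THF, −78 °C) then gives the silyloxypyrrole tetronic acid F3 in the flask. Aqueous 1 M HCl work-up cleaves the silyl enol ether with protonation at the ring CH next to nitrogen and returns the conjugated lactam, so the fallback comes back to the route at 26.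

Step 4. The liberated enedial may polymerise, or condensation may give isomeric or over-condensed lactams, lowering the throughput of the only source of the lactam ring. The fallback sets out from 6. Acylation with acryloyl chloride (Et3N, CH2Cl2, 0 °C) gives N-[(S)-2-methylbutyl]acrylamide F4. N-Allylation (NaH, allyl bromide, DMF, 0 °C) gives N-allyl-N-[(S)-2-methylbutyl]acrylamide F5. Ring-closing metathesis (Grubbs II, CH2Cl2, 40 °C) closes the five-membered unsaturated lactam, and the fallback comes back to the route at 8 before step 5.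

**Further compounds**
F1 | step 14 | ethyl (S,Z)-6-chloro-4-methyl-2-(propanoyloxy)hex-4-enoate | ClC/C=C(/C)C[C@H](OC(=O)CC)C(=O)OCC
F2 | step 16 | ethyl (2S,4Z,8S,9E,11E)-15-{2-[(tert-butyldimethylsilyl)oxy]-1-[(S)-2-methylbutyl]-1H-pyrrol-3-yl}-4,8,12-trimethyl-2-(propanoyloxy)pentadeca-4,9,11-trienoate | CC[C@H](C)Cn1ccc(CCC/C(C)=C/C=C/[C@@H](C)CC/C=C(/C)C[C@H](OC(=O)CC)C(=O)OCC)c1O[Si](C)(C)C(C)(C)C
F3 | step 16 | (S)-5-[(2Z,6S,7E,9E)-13-{2-[(tert-butyldimethylsilyl)oxy]-1-[(S)-2-methylbutyl]-1H-pyrrol-3-yl}-2,6,10-trimethyltrideca-2,7,9-trien-1-yl]-4-hydroxy-3-methylfuran-2(5H)-one | CC[C@H](C)Cn1ccc(CCC/C(C)=C/C=C/[C@@H](C)CC/C=C(/C)C[C@@H]2OC(=O)C(C)=C2O)c1O[Si](C)(C)C(C)(C)C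
F4 | step 4 | N-[(S)-2-methylbutyl]acrylamide | CC[C@H](C)CNC(=O)C=C
F5 | step 4 | N-allyl-N-[(S)-2-methylbutyl]acrylamide | CC[C@H](C)CN(CC=C)C(=O)C=C
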